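## Retrosynthetic overview

1. The target is reached by dealkylating its methyl ester / 8‑O‑methyl ether. The C16–O bond and the C15 stereocenter are made together by hydroxylating one terminal methyl of a plain 6‑methylheptan‑2‑yl side chain (key step, proposed new).
2. Side chain: C12–C13 by copper‑catalysed alkyl–alkyl coupling with 3‑methylbutylmagnesium bromide; C11 by ligand‑controlled copper hydride hydroboration of an isopropenyl group.
3. Benzene ring: [3+3] cyclocondensation of a 2‑formylcyclohexanone with methyl 4‑methoxy‑3‑oxobutanoate, which brings C6–CO2Me, C7–OH and C8–OMe.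
4. C1, C4 and the saturated ring come from (R)‑carvone via trans‑dihydrocarvone.
5. Ring order: the cyclohexane ring is bought with carvone; the aromatic ring is the only ring formed (step 3).

Convention: atom labels follow serrulatane numbering (C1 ring CH–CH3, C4 ring CH bearing the side chain, C5 aromatic CH, C6 C–CO2H, C7 and C8 C–OH, C11 side‑chain CH–CH3, C15 CH–CH3, C16 CH2OH); the target is (1R,4S,11S,15R).

The DTBM‑SEGPHOS enantiomer in step 4 and the P450 in step 7 are the ones that give 11S and 15R; the sense of each is checked on the first run.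

## Route

Step 1  
Reactants: 1 (R)-(−)-carvone  
Product: 3 (2R,5R)-2-methyl-5-(prop-1-en-2-yl)cyclohexan-1-one (trans-dihydrocarvone), via lithium enolate 2 (not isolated)  
Conditions: LiBH(s-Bu)3 (1.05 equiv), THF, −78 °C; then aq NH4Cl, −78 → 23 °C  
Reagents that add atoms: none  
Why: Conjugate (1,4) hydride reduction of the enone by the bulky borohydride leaves the isopropenyl group alone, and axial protonation of enolate 2 at low temperature places the new C1 methyl equatorial, trans to the carvone-derived C4 substituent (1R).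

Step 2  
Reactants: 3 (2R,5R)-2-methyl-5-(prop-1-en-2-yl)cyclohexan-1-one  
Product: 5 (3S,6R)-2-(hydroxymethylidene)-6-methyl-3-(prop-1-en-2-yl)cyclohexan-1-one, via kinetic lithium enolate 4 (not isolated)  
Conditions: LiN(i-Pr)2 (1.15 equiv), THF, −78 °C; HCO2CH2CF3 (1.5 equiv), −78 °C; aq HCl  
Reagents that add atoms: 2,2,2-trifluoroethyl formate, O=COCC(F)(F)F  
Why: Kinetic deprotonation at the less substituted methylene followed by crossed Claisen formylation with the activated formate functionalises C4a only; the product rests as its β-ketoaldehyde enolate, so the C1 stereocenter is not epimerised and no new one is formed.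

Step 3  
Reactants: 5 (3S,6R)-2-(hydroxymethylidene)-6-methyl-3-(prop-1-en-2-yl)cyclohexan-1-one; 6 methyl 4-methoxy-3-oxobutanoate  
Product: 8 methyl (5R,8S)-3-hydroxy-4-methoxy-5-methyl-8-(prop-1-en-2-yl)-5,6,7,8-tetrahydronaphthalene-2-carboxylate, via Knoevenagel adduct 7 (not isolated)  
Conditions: piperidinium acetate (20 mol %), MeOH, 23 °C; then NaOMe (2.2 equiv), MeOH, 65 °C; aq HCl  
Reagents that add atoms: none  
Why: Prelog-type [3+3] cyclocondensation: Knoevenagel condensation of the active methylene of 6 with the formyl carbon gives 7, then intramolecular aldol condensation of the methoxy-bearing carbon onto the ring ketone and enolisation aromatise the new ring, placing OMe at C8, OH at C7 and CO2Me at C6 with no new stereocenter.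

Step 4  
Reactants: 8 methyl (5R,8S)-3-hydroxy-4-methoxy-5-methyl-8-(prop-1-en-2-yl)-5,6,7,8-tetrahydronaphthalene-2-carboxylate  
Product: 10 methyl (5R,8S)-3-hydroxy-8-[(2R)-1-hydroxypropan-2-yl]-4-methoxy-5-methyl-5,6,7,8-tetrahydronaphthalene-2-carboxylate, via bis(pinacolboryl) intermediate 9 (not isolated)  
Conditions: CuCl (5 mol %), DTBM-SEGPHOS (6 mol %, of the handedness that delivers 9), KOt-Bu (10 mol %), HBpin (2.5 equiv), toluene, 40 °C; then NaBO3·4H2O, THF/H2O, 23 °C  
Reagents that add atoms: pinacolborane, CC1(C)OBOC1(C)C (the two boryl groups of 9); sodium perborate, [Na+].[O-]OB=O (the C12 oxygen of 10)  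
Why: Copper hydride-catalysed anti-Markovnikov asymmetric hydroboration of an unactivated 1,1-disubstituted alkene (a known reaction for branched-alkyl/methyl alkenes): ligand-controlled hydrocupration sets C11 (11S), σ-bond metathesis with HBpin gives 9 (the phenol is borylated in the flask), and perborate converts C–B into C–OH.

Step 5  
Reactants: 10 methyl (5R,8S)-3-hydroxy-8-[(2R)-1-hydroxypropan-2-yl]-4-methoxy-5-methyl-5,6,7,8-tetrahydronaphthalene-2-carboxylate  
Product: 11 methyl (5R,8S)-3-hydroxy-8-[(2R)-1-iodopropan-2-yl]-4-methoxy-5-methyl-5,6,7,8-tetrahydronaphthalene-2-carboxylate  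
Conditions: PPh3, I2, imidazole, CH2Cl2, 0 → 23 °C  
Reagents that add atoms: iodine, II  
Why: Appel-type iodination of the primary alcohol by SN2 displacement of the oxyphosphonium group; the hydrogen-bonded salicylate phenol, the ester and C11 are untouched.

Step 6  
Reactants: 11 methyl (5R,8S)-3-hydroxy-8-[(2R)-1-iodopropan-2-yl]-4-methoxy-5-methyl-5,6,7,8-tetrahydronaphthalene-2-carboxylate; 12 3-methylbutylmagnesium bromide  
Product: 13 methyl (5R,8S)-3-hydroxy-4-methoxy-5-methyl-8-[(2S)-6-methylheptan-2-yl]-5,6,7,8-tetrahydronaphthalene-2-carboxylate  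
Conditions: 12 (2.5 equiv), Li2CuCl4 (5 mol %), THF, −30 → 0 °C; aq NH4Cl  
Reagents that add atoms: none  
Why: Kochi copper-catalysed sp3–sp3 cross-coupling of a primary alkyl iodide with a primary Grignard reagent; the first equivalent of 12 deprotonates the phenol, whose magnesium phenoxide deactivates the neighbouring ester toward addition at this temperature.

Step 7  
Reactants: 13 methyl (5R,8S)-3-hydroxy-4-methoxy-5-methyl-8-[(2S)-6-methylheptan-2-yl]-5,6,7,8-tetrahydronaphthalene-2-carboxylate  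
Product: 14 methyl (5R,8S)-3-hydroxy-8-[(2S,6R)-7-hydroxy-6-methylheptan-2-yl]-4-methoxy-5-methyl-5,6,7,8-tetrahydronaphthalene-2-carboxylate  
Conditions: a cytochrome P450 ω-hydroxylase (2 mol %, chosen by screening to give the 15R alcohol), spinach ferredoxin, ferredoxin–NADP+ reductase, NADP+ (cat.), D-glucose (1.2 equiv), glucose dehydrogenase, catalase, 2-hydroxypropyl-β-cyclodextrin, 50 mM potassium phosphate pH 7.4, air, 30 °C  
Reagents that add atoms: dioxygen, O=O  
Why: Proposed new method: sterol-type P450 ω-hydroxylation transferred to a serrulatane; the ferryl-oxo haem (tetravalent iron, porphyrin radical cation) abstracts a hydrogen atom from the one terminal methyl that the narrow lipid channel holds over the iron and oxygen rebound forms the C16–O bond, so the weaker tertiary C15–H and benzylic C–H bonds are not reached and the choice between the two diastereotopic methyls sets C15; 13 carries the same 6-methylheptan-2-yl terminus as cholesterol, where P450s are known to distinguish the two terminal methyls; limiting glucose stops at the alcohol; closest known reactions are C26 hydroxylation of cholesterol and cholest-4-en-3-one by CYP27A1 and ω-hydroxylation of methyl-branched lipids by CYP124A1.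

Step 8  
Reactants: 14 methyl (5R,8S)-3-hydroxy-8-[(2S,6R)-7-hydroxy-6-methylheptan-2-yl]-4-methoxy-5-methyl-5,6,7,8-tetrahydronaphthalene-2-carboxylate  
Product: 15 (5R,8S)-3,4-dihydroxy-8-[(2S,6R)-7-hydroxy-6-methylheptan-2-yl]-5-methyl-5,6,7,8-tetrahydronaphthalene-2-carboxylic acid (CNP0455284.1)  
Conditions: AlCl3 (6 equiv), EtSH, CH2Cl2, 0 → 23 °C; aq HCl  
Reagents that add atoms: none  
Why: Hard Lewis acid/soft nucleophile dealkylation: ethanethiol attacks the O-methyl carbons of the AlCl3-bound aryl ether and ester by SN2, freeing the catechol and the acid while the primary alcohol and the four stereocenters are untouched.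

## Compound list

    1 | (R)-(−)-carvone | CC1=CC[C@H](CC1=O)C(C)=C | starting material
    2 | lithium (5R)-2-methyl-5-(prop-1-en-2-yl)cyclohex-1-en-1-olate | CC1=C([O-])C[C@@H](CC1)C(C)=C.[Li+] | intermediate
    3 | (2R,5R)-2-methyl-5-(prop-1-en-2-yl)cyclohexan-1-one | C[C@@H]1CC[C@H](CC1=O)C(C)=C | intermediate
    4 | lithium (3R,6R)-6-methyl-3-(prop-1-en-2-yl)cyclohex-1-en-1-olate | C[C@@H]1CC[C@H](C=C1[O-])C(C)=C.[Li+] | intermediate
    5 | (3S,6R)-2-(hydroxymethylidene)-6-methyl-3-(prop-1-en-2-yl)cyclohexan-1-one | C[C@@H]1CC[C@@H](C(C)=C)/C(=C/O)C1=O | intermediate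
    6 | methyl 4-methoxy-3-oxobutanoate | COCC(=O)CC(=O)OC | starting material
    7 | methyl 4-methoxy-2-{[(3R,6R)-3-methyl-2-oxo-6-(prop-1-en-2-yl)cyclohexyl]methylidene}-3-oxobutanoate (ring C1 and alkene geometry undefined) | C[C@@H]1CC[C@@H](C(C)=C)C(C=C(C(=O)OC)C(=O)COC)C1=O | intermediate
    8 | methyl (5R,8S)-3-hydroxy-4-methoxy-5-methyl-8-(prop-1-en-2-yl)-5,6,7,8-tetrahydronaphthalene-2-carboxylate | C=C(C)[C@@H]1CC[C@@H](C)c2c1cc(C(=O)OC)c(O)c2OC | intermediate
    9 | methyl (5R,8S)-4-methoxy-5-methyl-3-[(4,4,5,5-tetramethyl-1,3,2-dioxaborolan-2-yl)oxy]-8-[(2S)-1-(4,4,5,5-tetramethyl-1,3,2-dioxaborolan-2-yl)propan-2-yl]-5,6,7,8-tetrahydronaphthalene-2-carboxylate | C[C@@H](CB1OC(C)(C)C(C)(C)O1)[C@@H]2CC[C@@H](C)c3c2cc(C(=O)OC)c(OB4OC(C)(C)C(C)(C)O4)c3OC | intermediate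
    10 | methyl (5R,8S)-3-hydroxy-8-[(2R)-1-hydroxypropan-2-yl]-4-methoxy-5-methyl-5,6,7,8-tetrahydronaphthalene-2-carboxylate | OC[C@H](C)[C@@H]1CC[C@@H](C)c2c1cc(C(=O)OC)c(O)c2OC | intermediate
    11 | methyl (5R,8S)-3-hydroxy-8-[(2R)-1-iodopropan-2-yl]-4-methoxy-5-methyl-5,6,7,8-tetrahydronaphthalene-2-carboxylate | IC[C@H](C)[C@@H]1CC[C@@H](C)c2c1cc(C(=O)OC)c(O)c2OC | intermediate
    12 | 3-methylbutylmagnesium bromide | CC(C)CC[Mg]Br | starting material
    13 | methyl (5R,8S)-3-hydroxy-4-methoxy-5-methyl-8-[(2S)-6-methylheptan-2-yl]-5,6,7,8-tetrahydronaphthalene-2-carboxylate | CC(C)CCC[C@H](C)[C@@H]1CC[C@@H](C)c2c1cc(C(=O)OC)c(O)c2OC | intermediate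
    14 | methyl (5R,8S)-3-hydroxy-8-[(2S,6R)-7-hydroxy-6-methylheptan-2-yl]-4-methoxy-5-methyl-5,6,7,8-tetrahydronaphthalene-2-carboxylate | C[C@@H](CO)CCC[C@H](C)[C@@H]1CC[C@@H](C)c2c1cc(C(=O)OC)c(O)c2OC | intermediate
    15 | (5R,8S)-3,4-dihydroxy-8-[(2S,6R)-7-hydroxy-6-methylheptan-2-yl]-5-methyl-5,6,7,8-tetrahydronaphthalene-2-carboxylic acid | C[C@@H](CO)CCC[C@H](C)[C@@H]1CC[C@@H](C)c2c1cc(C(=O)O)c(O)c2O | target

## Step count

Total steps: 8. Longest linear sequence: 8 (1 → 15); 6 and 12 are purchased.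

## Steps most likely to fail

**Step 7 (proposed ω-hydroxylation).** Risks are low turnover on a non-sterol substrate, attack on the other methyl, or over-oxidation to the C16 acid. The fallback uses known chemistry and takes C15 from the chiral pool. It sets out from 8. The hydroboration of step 4 is run without the oxidative work-up, and the alkylboronate is isolated after aqueous work-up as methyl (5R,8S)-3-hydroxy-4-methoxy-5-methyl-8-[(2S)-1-(4,4,5,5-tetramethyl-1,3,2-dioxaborolan-2-yl)propan-2-yl]-5,6,7,8-tetrahydronaphthalene-2-carboxylate F1. Suzuki–Miyaura coupling (Pd(OAc)2, RuPhos, K3PO4, toluene/H2O, 80 °C) with the known Roche-ester-derived vinyl iodide ({[(2R,3E)-4-iodo-2-methylbut-3-en-1-yl]oxy}methyl)benzene F2 gives methyl (5R,8S)-8-[(2S,4E,6R)-7-(benzyloxy)-6-methylhept-4-en-2-yl]-3-hydroxy-4-methoxy-5-methyl-5,6,7,8-tetrahydronaphthalene-2-carboxylate F3. Hydrogen over Pd/C (EtOAc/MeOH) saturates the alkene and cleaves the benzyl ether, and the route is rejoined at 14.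

**Step 3 (benzannulation).** Risks are a sluggish Knoevenagel step on the enolised ketoaldehyde 5, diversion to a 2-pyranone, or partial epimerisation at C1 under methoxide. The fallback sets out from 3. Its kinetic enolate 4 is added at −78 °C to methyl 2-(ethoxymethylidene)-4-methoxy-3-oxobutanoate F4 (made from 6 with HC(OEt)3 and Ac2O). Conjugate addition and loss of ethoxide give adduct 7 directly, without 5. NaOMe in MeOH then closes and aromatises the ring, and the route is rejoined at 8.

**Step 4 (C11 by hydroboration).** The risk is insufficient catalyst control next to the hindered benzylic C4. The fallback sets out from 8. A Me2AlCl-promoted carbonyl-ene reaction with paraformaldehyde (CH2Cl2, −78 → 0 °C) gives methyl (5R,8S)-3-hydroxy-8-(4-hydroxybut-1-en-2-yl)-4-methoxy-5-methyl-5,6,7,8-tetrahydronaphthalene-2-carboxylate F5. Asymmetric hydrogenation of the 1,1-disubstituted alkene (H2, 50 bar, [Ir(cod)((S)-t-Bu-PHOX)][B(C6H3(CF3)2)4], CH2Cl2) sets C11 in methyl (5R,8S)-3-hydroxy-8-[(2S)-4-hydroxybutan-2-yl]-4-methoxy-5-methyl-5,6,7,8-tetrahydronaphthalene-2-carboxylate F6. PPh3/I2/imidazole gives methyl (5R,8S)-3-hydroxy-8-[(2S)-4-iodobutan-2-yl]-4-methoxy-5-methyl-5,6,7,8-tetrahydronaphthalene-2-carboxylate F7. Li2CuCl4-catalysed coupling with 2-methylpropylmagnesium bromide rejoins the route at 13.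

Further compounds

    F1 | step 7 | methyl (5R,8S)-3-hydroxy-4-methoxy-5-methyl-8-[(2S)-1-(4,4,5,5-tetramethyl-1,3,2-dioxaborolan-2-yl)propan-2-yl]-5,6,7,8-tetrahydronaphthalene-2-carboxylate | C[C@@H](CB1OC(C)(C)C(C)(C)O1)[C@@H]2CC[C@@H](C)c3c2cc(C(=O)OC)c(O)c3OC
    F2 | step 7 | ({[(2R,3E)-4-iodo-2-methylbut-3-en-1-yl]oxy}methyl)benzene | C[C@@H](COCc1ccccc1)/C=C/I
    F3 | step 7 | methyl (5R,8S)-8-[(2S,4E,6R)-7-(benzyloxy)-6-methylhept-4-en-2-yl]-3-hydroxy-4-methoxy-5-methyl-5,6,7,8-tetrahydronaphthalene-2-carboxylate | C[C@@H](COCc1ccccc1)/C=C/C[C@H](C)[C@@H]2CC[C@@H](C)c3c2cc(C(=O)OC)c(O)c3OC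
    F4 | step 3 | methyl 2-(ethoxymethylidene)-4-methoxy-3-oxobutanoate | CCOC=C(C(=O)OC)C(=O)COC
    F5 | step 4 | methyl (5R,8S)-3-hydroxy-8-(4-hydroxybut-1-en-2-yl)-4-methoxy-5-methyl-5,6,7,8-tetrahydronaphthalene-2-carboxylate | C=C(CCO)[C@@H]1CC[C@@H](C)c2c1cc(C(=O)OC)c(O)c2OC
    F6 | step 4 | methyl (5R,8S)-3-hydroxy-8-[(2S)-4-hydroxybutan-2-yl]-4-methoxy-5-methyl-5,6,7,8-tetrahydronaphthalene-2-carboxylate | OCC[C@H](C)[C@@H]1CC[C@@H](C)c2c1cc(C(=O)OC)c(O)c2OC
    F7 | step 4 | methyl (5R,8S)-3-hydroxy-8-[(2S)-4-iodobutan-2-yl]-4-methoxy-5-methyl-5,6,7,8-tetrahydronaphthalene-2-carboxylate | ICC[C@H](C)[C@@H]1CC[C@@H](C)c2c1cc(C(=O)OC)c(O)c2OC
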